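Ring C is disconnected at the C8=C9 enone double bond, which is endocyclic in the nine-membered ring C, exocyclic to the five-membered ring B and conjugated with the C7 ketone, C8 lying beside the quaternary C16 (numbering in the remark below). In one operation SmI2 converts a C8 gem-dichloride into a samarium enolate, joins it to a tethered C9 aldehyde and expels the new β-oxygen, so ring C and the enone arise together. The precursor is a cis-fused 8,8-dichlorohydrindanone that already carries both acetates and, on C16, a propyl chain ending in an N-Boc-N-(3-oxopropyl)amino group; dichloroketene cycloaddition and diazomethane ring expansion on a cyclohexene diacetate supply it.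

Key step: step 13

Remark on numbering: positions are those of the target throughout. C1 is the acetoxy methine, C3 the methyl/acetoxy carbon, C5 the ring-fusion CH, C7 the ketone, C8=C9 the alkene, N12 the amine and C16 the quaternary ring-fusion carbon. Ring A is C1–C5 plus C16, ring B is C5–C8 plus C16, ring C is C8–C16.

Assumptions: the target is taken as the open amino ketone drawn, not as a transannular carbinolamine. tert-Butyl N-allylcarbamate and (3-bromopropoxy)(tert-butyl)diphenylsilane are taken as commercial.

Step 1
Reactants: 1 3-methylcyclohex-2-en-1-one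
Product: 3 (S)-3-hydroxy-3-methylcyclohexan-1-one, via boronate 2 (not isolated)
Conditions: CuCl (5 mol %), QuinoxP* (6 mol %, enantiomer giving the 3R boronate), NaOtBu (10 mol %), B2pin2, MeOH, THF, rt; then NaBO3·4H2O, THF/H2O, rt
Reagents that add atoms: bis(pinacolato)diboron, CC1(C)OB(OC1(C)C)B1OC(C)(C)C(C)(C)O1 (boryl group of 2); sodium perborate, [Na+].[O-]OB=O (hydroxyl oxygen of 3)
Why: Enantioselective copper-boryl conjugate addition to the β,β-disubstituted enone sets the quaternary C3 centre under ligand control, and perborate oxidation of the C–B bond proceeds with retention (the descriptor changes from R to S only through CIP priorities).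

Step 2
Reactants: 3 (S)-3-hydroxy-3-methylcyclohexan-1-one
Product: 4 (S)-3-methyl-3-(triethylsilyloxy)cyclohexan-1-one
Conditions: TESOTf, 2,6-lutidine, CH2Cl2, −78 to 0 °C
Reagents that add atoms: triethylsilyl trifluoromethanesulfonate, CC[Si](CC)(CC)OS(=O)(=O)C(F)(F)F
Why: Silyl triflate silylation of the hindered tertiary alcohol; the silyl ether blocks retro-aldol cleavage and β-elimination of the β-oxygenated ketone in the base and palladium steps that follow.

Step 3
Reactants: 4 (S)-3-methyl-3-(triethylsilyloxy)cyclohexan-1-one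
Product: 6 (S)-5-methyl-5-(triethylsilyloxy)cyclohex-2-en-1-one, via trimethylsilyl enol ether 5 (not isolated)
Conditions: LDA, THF, −78 °C, then TMSCl; then Pd(OAc)2 (10 mol %), O2 (1 atm), DMSO, rt
Reagents that add atoms: chlorotrimethylsilane, C[Si](C)(C)Cl (silyl group of 5 only)
Why: Kinetic deprotonation takes the CH2 remote from the quaternary carbon (future C16), and Saegusa–Ito oxidation can only give the C5=C16 enone because C3 bears no hydrogen.

Step 4
Reactants: 6 (S)-5-methyl-5-(triethylsilyloxy)cyclohex-2-en-1-one
Product: 7 (S)-2-iodo-5-methyl-5-(triethylsilyloxy)cyclohex-2-en-1-one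
Conditions: I2, pyridine, CH2Cl2, 0 °C to rt
Reagents that add atoms: iodine, II
Why: α-Iodination of the enone by addition–elimination: pyridine adds reversibly to the β-carbon, the enolate is iodinated at C16 and pyridine is expelled (Baylis–Hillman-type mechanism).

Step 5
Reactants: 7 (S)-2-iodo-5-methyl-5-(triethylsilyloxy)cyclohex-2-en-1-one
Product: 9 (1S,5S)-2-iodo-5-methylcyclohex-2-ene-1,5-diol (hydroxyls cis), via silyl-protected iodo alcohol 8 (not isolated)
Conditions: (R)-2-methyl-CBS-oxazaborolidine (20 mol %), BH3·SMe2, THF, −20 °C; MeOH quench; then 1 M HCl, MeOH/THF, 0 °C to rt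
Reagents that add atoms: none
Why: Corey–Bakshi–Shibata reduction in which the iodovinyl arm is the large group, so the catalyst should deliver hydride to the face that gives the 1S carbinol cis to the C3 oxygen (reagent control over the remote C3 centre); the acidic methanol work-up then hydrolyses the tertiary silyl ether.

Step 6
Reactants: 10 tert-butyl N-allylcarbamate; 11 (3-bromopropoxy)(tert-butyl)diphenylsilane
Product: 12 tert-butyl N-allyl-N-[3-(tert-butyldiphenylsilyloxy)propyl]carbamate
Conditions: NaH, DMF, 0 °C to rt
Reagents that add atoms: none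
Why: SN2 N-alkylation of the carbamate sodium salt by a primary bromide; the future aldehyde carbon is carried as a silyl-protected alcohol because an acetal would not survive ZnCl2 with an acid chloride and a free aldehyde would not survive diazomethane.

Step 7
Reactants: 12 tert-butyl N-allyl-N-[3-(tert-butyldiphenylsilyloxy)propyl]carbamate; 9 (1S,5S)-2-iodo-5-methylcyclohex-2-ene-1,5-diol
Product: 14 tert-butyl N-[3-(tert-butyldiphenylsilyloxy)propyl]-N-{3-[(4S,6S)-4,6-dihydroxy-4-methylcyclohex-1-en-1-yl]propyl}carbamate, via alkylborane 13 (not isolated)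
Conditions: 9-BBN, THF, rt; then 9, PdCl2(dppf) (5 mol %), AsPh3, Cs2CO3, DMF/H2O, rt
Reagents that add atoms: 9-borabicyclo[3.3.1]nonane, B1C2CCCC1CCC2 (boron bicycle of 13 only)
Why: Anti-Markovnikov hydroboration of the terminal alkene followed by B-alkyl Suzuki–Miyaura coupling with the vinyl iodide forms the C15–C16 bond without moving the alkene; free hydroxyls, carbamate and silyl ether are tolerated.

Step 8
Reactants: 14 coupled cis-diol
Product: 15 (1S,5S)-2-{3-[(tert-butoxycarbonyl)(3-(tert-butyldiphenylsilyloxy)propyl)amino]propyl}-5-methylcyclohex-2-ene-1,5-diyl diacetate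
Conditions: Ac2O, Et3N, DMAP, CH2Cl2, rt
Reagents that add atoms: acetic anhydride, CC(=O)OC(C)=O
Why: DMAP-catalysed (Steglich-type) acylation esterifies the secondary allylic alcohol quickly and the tertiary alcohol on prolonged reaction, with no stereocentre touched.

Step 9
Reactants: 15 cyclohexene diacetate; 16 trichloroacetyl chloride
Product: 18 cis-fused 8,8-dichlorobicyclo[4.2.0]octan-7-one diacetate (carbonyl on C5, CCl2 on C16, four-membered ring on the face of both acetoxy groups, anti to the C3 methyl), via dichloroketene 17 (not isolated)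
Conditions: Zn–Cu couple, 16 added slowly, DME, Et2O, rt
Reagents that add atoms: none
Why: Ketene–alkene [2+2] cycloaddition: the ketene carbonyl carbon bonds to the less substituted C5 and the CCl2 carbon to C16, suprafacially, so the fusion is cis; attack should come anti to the C3 methyl, which is axial in the half-chair that keeps both cis acetoxy groups (pseudo)equatorial and the allylic C1–O bond near the alkene plane, and this sets C5 and C16.

Step 10
Reactants: 18 dichlorocyclobutanone diacetate
Product: 19 cis-fused 8,8-dichlorohydrindan-7-one diacetate with the N-Boc silyloxypropyl arm on C16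
Conditions: CH2N2, Et2O, MeOH (cat.), 0 °C to rt
Reagents that add atoms: diazomethane, C=[N+]=[N-]
Why: Diazomethane ring expansion of an α,α-dichlorocyclobutanone (Tiffeneau–Demjanov type): the non-chlorinated, more electron-rich C5 migrates with retention, placing the new CH2 (C6) between the carbonyl and C5, and the less strained cyclopentanone does not react further.

Step 11
Reactants: 19 dichlorohydrindanone silyl ether
Product: 20 dichlorohydrindanone diacetate with an N-Boc-N-(3-hydroxypropyl)aminopropyl arm
Conditions: HF·pyridine, pyridine, THF, 0 °C to rt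
Reagents that add atoms: none
Why: Fluoride desilylation of the primary silyl ether under buffered, weakly acidic conditions that spare the acetates, the carbamate and the base-sensitive dichloroketone (which has no β-hydrogen on the chlorinated side).

Step 12
Reactants: 20 primary alcohol
Product: 21 8,8-dichlorohydrindanone diacetate with an N-Boc-N-(3-oxopropyl)aminopropyl arm
Conditions: Dess–Martin periodinane, CH2Cl2, 0 °C to rt
Reagents that add atoms: none
Why: Dess–Martin oxidation gives the aldehyde under near-neutral conditions without over-oxidation; the N-Boc β-amino aldehyde is used directly.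

Step 13
Reactants: 21 dichloro keto aldehyde
Product: 24 N-Boc tricyclic enone diacetate (ring C closed, C8=C9 with C10 cis to C16), via samarium chloro-enolate 22 (not isolated), via samarium chloro-aldolate 23 (not isolated)
Conditions: SmI2 (0.1 M in THF, 5 equiv) added slowly to 21 (0.005 M in THF), −78 °C to rt; sat. aq. NH4Cl
Reagents that add atoms: samarium diiodide, I[Sm]I (metal of 22 and 23 only)
Why: Proposed new method: two-electron reduction of one C8–Cl bond gives a trivalent samarium chloro-enolate whose oxophilic metal binds the tethered aldehyde, so C8 adds to C9 in a templated Reformatsky-type aldol step; reduction of the second C8–Cl bond then gives an enolate that expels the C9 samarium alkoxide by β-elimination, forming the enone. The closest known reactions are the SmI2-promoted intramolecular Reformatsky closure of medium rings from α-halo carbonyl compounds and the intermolecular SmI2 aldol–elimination of α,α-dichloro carbonyl compounds with aldehydes to E-enones; joining them in a nine-membered closure is the untested element. Ring C closes in a 9-exo-trig mode, the enolate carbon C8 attacking the aldehyde carbon C9 with the aldehyde oxygen outside the ring. No stereocentre is created that survives, since the C8 and C9 centres of the aldolate are both destroyed, and the alkene geometry (C10 cis to C16, E by CIP) is the one a nine-membered ring and elimination from the chelated aldolate can accommodate. Site selectivity is secured because only C8 carries halogen, chemoselectivity because α-chloro ketones are reduced far faster than aliphatic aldehydes or acetates by SmI2 in THF without HMPA, and ring closure over oligomerisation by high dilution.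

Step 14
Reactants: 24 N-Boc tricyclic enone diacetate
Product: 26 target amino enone diacetate (1S,3S,5S,16S in the numbering above), via trifluoroacetate salt 25 (not isolated)
Conditions: TFA/CH2Cl2 (1:5), 0 °C; then sat. aq. NaHCO3
Reagents that add atoms: trifluoroacetic acid, OC(=O)C(F)(F)F (counter-ion of 25 only)
Why: Acidolysis of the tert-butyl carbamate (loss of isobutene and CO2) should be much faster at 0 °C than ionisation of the tertiary acetate, which the 1,3-acetoxy group retards, and the bicarbonate work-up frees the secondary amine.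

Compound list
1 | 3-methylcyclohex-2-en-1-one | CC1=CC(=O)CCC1 | starting material
2 | (R)-3-methyl-3-(4,4,5,5-tetramethyl-1,3,2-dioxaborolan-2-yl)cyclohexan-1-one | O=C1C[C@@](C)(B2OC(C)(C)C(C)(C)O2)CCC1 | intermediate (not isolated)
3 | (S)-3-hydroxy-3-methylcyclohexan-1-one | O=C1C[C@@](C)(O)CCC1 | intermediate
4 | (S)-3-methyl-3-(triethylsilyloxy)cyclohexan-1-one | O=C1C[C@@](C)(O[Si](CC)(CC)CC)CCC1 | intermediate
5 | kinetic trimethylsilyl enol ether of 4 (enol double bond away from the quaternary carbon) | C[Si](C)(C)OC1=CCC[C@](C)(O[Si](CC)(CC)CC)C1 | intermediate (not isolated)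
6 | (S)-5-methyl-5-(triethylsilyloxy)cyclohex-2-en-1-one | O=C1C[C@@](C)(O[Si](CC)(CC)CC)CC=C1 | intermediate
7 | (S)-2-iodo-5-methyl-5-(triethylsilyloxy)cyclohex-2-en-1-one | O=C1C[C@@](C)(O[Si](CC)(CC)CC)CC=C1I | intermediate
8 | (1S,5S)-2-iodo-5-methyl-5-(triethylsilyloxy)cyclohex-2-en-1-ol | O[C@H]1C[C@@](C)(O[Si](CC)(CC)CC)CC=C1I | intermediate (not isolated)
9 | (1S,5S)-2-iodo-5-methylcyclohex-2-ene-1,5-diol | O[C@H]1C[C@@](C)(O)CC=C1I | intermediate
10 | tert-butyl N-allylcarbamate | C=CCNC(=O)OC(C)(C)C | starting material
11 | (3-bromopropoxy)(tert-butyl)diphenylsilane | BrCCCO[Si](c1ccccc1)(c1ccccc1)C(C)(C)C | starting material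
12 | tert-butyl N-allyl-N-[3-(tert-butyldiphenylsilyloxy)propyl]carbamate | C=CCN(CCCO[Si](c1ccccc1)(c1ccccc1)C(C)(C)C)C(=O)OC(C)(C)C | intermediate
13 | B-alkyl-9-BBN adduct of 12 (boron on the terminal carbon) | CC(C)(C)OC(=O)N(CCCB1C2CCCC1CCC2)CCCO[Si](c1ccccc1)(c1ccccc1)C(C)(C)C | intermediate (not isolated)
14 | tert-butyl N-[3-(tert-butyldiphenylsilyloxy)propyl]-N-{3-[(4S,6S)-4,6-dihydroxy-4-methylcyclohex-1-en-1-yl]propyl}carbamate | O[C@H]1C[C@@](C)(O)CC=C1CCCN(CCCO[Si](c2ccccc2)(c2ccccc2)C(C)(C)C)C(=O)OC(C)(C)C | intermediate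
15 | (1S,5S)-2-{3-[(tert-butoxycarbonyl)(3-(tert-butyldiphenylsilyloxy)propyl)amino]propyl}-5-methylcyclohex-2-ene-1,5-diyl diacetate | CC(=O)O[C@H]1C[C@@](C)(OC(C)=O)CC=C1CCCN(CCCO[Si](c2ccccc2)(c2ccccc2)C(C)(C)C)C(=O)OC(C)(C)C | intermediate
16 | trichloroacetyl chloride | ClC(=O)C(Cl)(Cl)Cl | starting material
17 | dichloroketene | ClC(Cl)=C=O | intermediate (not isolated)
18 | cis-fused dichlorocyclobutanone diacetate (C=O on C5, CCl2 on C16, ring on the acetoxy face) | CC(=O)O[C@H]1C[C@@](C)(OC(C)=O)C[C@H]2C(=O)C(Cl)(Cl)[C@]21CCCN(CCCO[Si](c3ccccc3)(c3ccccc3)C(C)(C)C)C(=O)OC(C)(C)C | intermediate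
19 | cis-fused 8,8-dichlorohydrindan-7-one diacetate, silyl-protected arm | CC(=O)O[C@H]1C[C@@](C)(OC(C)=O)C[C@H]2CC(=O)C(Cl)(Cl)[C@]21CCCN(CCCO[Si](c3ccccc3)(c3ccccc3)C(C)(C)C)C(=O)OC(C)(C)C | intermediate
20 | 8,8-dichlorohydrindan-7-one diacetate, N-Boc-N-(3-hydroxypropyl) arm | CC(=O)O[C@H]1C[C@@](C)(OC(C)=O)C[C@H]2CC(=O)C(Cl)(Cl)[C@]21CCCN(CCCO)C(=O)OC(C)(C)C | intermediate
21 | 8,8-dichlorohydrindan-7-one diacetate, N-Boc-N-(3-oxopropyl) arm (key-step precursor) | CC(=O)O[C@H]1C[C@@](C)(OC(C)=O)C[C@H]2CC(=O)C(Cl)(Cl)[C@]21CCCN(CCC=O)C(=O)OC(C)(C)C | intermediate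
22 | samarium C7-enolate of the 8-chloro ketone (aldehyde arm intact) | CC(=O)O[C@H]1C[C@@](C)(OC(C)=O)C[C@H]2CC(O[Sm](I)I)=C(Cl)[C@]21CCCN(CCC=O)C(=O)OC(C)(C)C | intermediate (not isolated)
23 | ring-C-closed 8-chloro ketone with C9 samarium alkoxide (C8 and C9 configurations transient, not specified) | CC(=O)O[C@H]1C[C@@](C)(OC(C)=O)C[C@H]2CC(=O)C3(Cl)C(O[Sm](I)I)CCN(C(=O)OC(C)(C)C)CCC[C@@]321 | intermediate (not isolated)
24 | N-Boc tricyclic enone diacetate (key-step product) | CC(=O)O[C@H]1C[C@@](C)(OC(C)=O)C[C@H]2CC(=O)/C3=C/CCN(C(=O)OC(C)(C)C)CCC[C@@]321 | intermediate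
25 | trifluoroacetate salt of the target amine | CC(=O)O[C@H]1C[C@@](C)(OC(C)=O)C[C@H]2CC(=O)/C3=C/CC[NH2+]CCC[C@@]321.[O-]C(=O)C(F)(F)F | intermediate (not isolated)
26 | target amino enone diacetate (CNP0120442.1) | CC(=O)O[C@H]1C[C@@](C)(OC(C)=O)C[C@H]2CC(=O)/C3=C/CCNCCC[C@@]321 | target

Total step count: 14. Longest linear sequence: 13 (steps 1–5 and 7–14).

Steps most likely to fail

1. Step 13 (proposed new method). After the first reduction the chloro-enolate may be protonated, may take the nearby C1 acetyl group, or may aldolise between molecules faster than it closes the nine-membered ring; the aldehyde may also be reduced before it is attacked. The fallback uses known reactions and sets out from 21. Radical mono-dechlorination (Bu3SnH, 1 equiv, Et3B/air, toluene, 0 °C) gives the 8-monochloro keto aldehyde F1 as a mixture of C8 epimers. SmI2 (2.2 equiv, THF, high dilution) then effects the established intramolecular Reformatsky closure to the nine-membered β-hydroxy ketone F2. Mesylation (MsCl, Et3N, CH2Cl2, 0 °C) gives the C9 mesylate F3, and DBU eliminates it to the conjugated enone, rejoining the route at 24.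

2. Step 9. The alkene is deactivated by the allylic acetate, so ketene oligomerisation may outrun cycloaddition, and facial selectivity may be poor if the half-chair with axial acetoxy groups reacts. The fallback sets out from 14. Both ring hydroxyls are silylated (TESOTf, 2,6-lutidine) to the bis(triethylsilyl) ether F4; bulky silyloxy groups cannot sit syn-diaxial, which holds the C3 methyl axial, and they withdraw less electron density than acetates. The same dichloroketene cycloaddition gives the dichlorocyclobutanone F5, and diazomethane gives the dichlorocyclopentanone F6. PPTS in MeOH removes the two triethylsilyl groups but not the primary tert-butyldiphenylsilyl ether, giving the ring diol F7. Ac2O, DMAP and Et3N convert this into the diacetate, rejoining at 19.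

3. Step 5. Mismatched double diastereoselection between the catalyst and the C3 centre may erode facial selectivity at C1. The fallback sets out from 7 and replaces reagent control by internal delivery plus inversion. HF·pyridine frees the tertiary alcohol, giving the hydroxy iodoenone F8. Me4NBH(OAc)3 in MeCN/AcOH (Evans–Saksena reduction, hydride delivered from the C3 oxygen) gives the trans-1,3-diol F9, the C1 epimer of 9. Mitsunobu reaction with 4-nitrobenzoic acid (PPh3, DIAD) inverts C1 and gives the 4-nitrobenzoate F10; the tertiary alcohol does not react. K2CO3 in MeOH cleaves the ester, rejoining at 9.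

Further compounds
F1 | step 13 | 8-monochloro keto aldehyde (C8 epimers) | CC(=O)O[C@H]1C[C@@](C)(OC(C)=O)C[C@H]2CC(=O)C(Cl)[C@]21CCCN(CCC=O)C(=O)OC(C)(C)C
F2 | step 13 | ring-C-closed β-hydroxy ketone (C8, C9 epimers) | CC(=O)O[C@H]1C[C@@](C)(OC(C)=O)C[C@H]2CC(=O)C3C(O)CCN(C(=O)OC(C)(C)C)CCC[C@@]321
F3 | step 13 | C9 mesylate of F2 | CC(=O)O[C@H]1C[C@@](C)(OC(C)=O)C[C@H]2CC(=O)C3C(OS(C)(=O)=O)CCN(C(=O)OC(C)(C)C)CCC[C@@]321
F4 | step 9 | bis(triethylsilyl) ether of 14 | CC[Si](CC)(CC)O[C@H]1C[C@@](C)(O[Si](CC)(CC)CC)CC=C1CCCN(CCCO[Si](c2ccccc2)(c2ccccc2)C(C)(C)C)C(=O)OC(C)(C)C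
F5 | step 9 | bis(triethylsilyl) dichlorocyclobutanone | CC[Si](CC)(CC)O[C@H]1C[C@@](C)(O[Si](CC)(CC)CC)C[C@H]2C(=O)C(Cl)(Cl)[C@]21CCCN(CCCO[Si](c3ccccc3)(c3ccccc3)C(C)(C)C)C(=O)OC(C)(C)C
F6 | step 9 | bis(triethylsilyl) dichlorocyclopentanone | CC[Si](CC)(CC)O[C@H]1C[C@@](C)(O[Si](CC)(CC)CC)C[C@H]2CC(=O)C(Cl)(Cl)[C@]21CCCN(CCCO[Si](c3ccccc3)(c3ccccc3)C(C)(C)C)C(=O)OC(C)(C)C
F7 | step 9 | dichlorocyclopentanone ring diol | O[C@H]1C[C@@](C)(O)C[C@H]2CC(=O)C(Cl)(Cl)[C@]21CCCN(CCCO[Si](c3ccccc3)(c3ccccc3)C(C)(C)C)C(=O)OC(C)(C)C
F8 | step 5 | (S)-5-hydroxy-2-iodo-5-methylcyclohex-2-en-1-one | O=C1C[C@@](C)(O)CC=C1I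
F9 | step 5 | (1R,5S)-2-iodo-5-methylcyclohex-2-ene-1,5-diol (trans-diol) | O[C@@H]1C[C@@](C)(O)CC=C1I
F10 | step 5 | (1S,5S)-5-hydroxy-2-iodo-5-methylcyclohex-2-en-1-yl 4-nitrobenzoate | O=C(O[C@H]1C[C@@](C)(O)CC=C1I)c1ccc(cc1)[N+](=O)[O-]
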